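The route rests on cutting the furanone ring between its CH= carbon (C2) and its ketone carbon (C1); germacrane numbering is used throughout. The vinylogous ester O–C3=C2–C1=O of this ring is the cyclised form of an α′-hydroxy ynone, so C2≡C3 can enter as the alkyne of a (Z)-enyne and C1 as an aldehyde. A CrCl2/NiCl2 addition of the alkynyl iodide to the α-hydroxy aldehyde closes the ten-membered carbocycle at C1–C2 in one operation; both C1 carbinol epimers converge on oxidation, and gold-catalysed transannular attack of the C10 hydroxyl on C3 then completes the furanone. The precursor is a trans α-methylene-γ-butyrolactone carrying the (Z)-iodoenyne at C6 and the acyloxy aldehyde chain at C7.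

Key step: step 16

Remark: numbering is C1 ring ketone, C2 ring CH=, C3 enol-ether carbon, C4=C5 the Z alkene, C6 lactone O–CH, C7, C8 acyloxy carbon, C9 CH2, C10 quaternary carbon, C11–C13 the methylene-lactone carbons; 1, 4, 5 and 10 are taken as commercial single isomers.

Step 1
Reactants: 1 (Z)-3-methylpent-2-en-4-yn-1-ol
Product: 2 (Z)-3-methyl-5-(triisopropylsilyl)pent-2-en-4-yn-1-ol
Conditions: n-BuLi (2.1 equiv), THF, −78 to −20 °C; i-Pr3SiCl (1.05 equiv), −78 °C to rt; aq NH4Cl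
Reagents that add atoms: chlorotriisopropylsilane, CC(C)[Si](Cl)(C(C)C)C(C)C
Why: C-silylation of the alkoxide–acetylide dianion should occur at the far more nucleophilic acetylide carbon, and the bulky silyl cap should survive the later hydroxide, carbanion and enolate steps.

Step 2
Reactants: 2 (Z)-3-methyl-5-(triisopropylsilyl)pent-2-en-4-yn-1-ol
Product: 3 (Z)-3-methyl-5-(triisopropylsilyl)pent-2-en-4-ynal
Conditions: activated MnO2 (15 equiv), CH2Cl2, rt
Reagents that add atoms: none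
Why: Heterogeneous MnO2 oxidation of the allylic alcohol should stop at the enal and keep the Z geometry, since no acid or base is present.

Step 3
Reactants: 4 (S)-4-benzyloxazolidin-2-one; 5 methyl 4-chloro-4-oxobutanoate
Product: 6 methyl 4-[(4S)-4-benzyl-2-oxooxazolidin-3-yl]-4-oxobutanoate
Conditions: n-BuLi (1.05 equiv), THF, −78 °C; then 5, −78 to 0 °C
Reagents that add atoms: none
Why: N-acylation of the lithiated oxazolidinone by the acid chloride, which is far more electrophilic than the methyl ester.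

Step 4
Reactants: 6 methyl 4-[(4S)-4-benzyl-2-oxooxazolidin-3-yl]-4-oxobutanoate; 3 (Z)-3-methyl-5-(triisopropylsilyl)pent-2-en-4-ynal
Product: 8 (4S)-4-benzyl-3-{(2R,3S)-2-[(1Z)-2-methyl-4-(triisopropylsilyl)but-1-en-3-yn-1-yl]-5-oxooxolane-3-carbonyl}oxazolidin-2-one, via aldol adduct 7 (not isolated)
Conditions: n-Bu2BOTf (1.15 equiv), i-Pr2NEt (1.3 equiv), CH2Cl2, 0 °C; 3, −78 to 0 °C; pH 7 buffer, MeOH, H2O2; then PPTS (cat.), toluene, 50 °C
Reagents that add atoms: none
Why: Evans syn-aldol, in which the Z boron enolate reacts through a Zimmerman–Traxler chair on the face away from the benzyl group and so sets C7 and C6 (3S,4R in 7), followed by lactonisation of the C6 hydroxyl onto the methyl ester to give the trans lactone.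

Step 5
Reactants: 8 lactone imide
Product: 9 (2R,3S)-2-[(1Z)-2-methyl-4-(triisopropylsilyl)but-1-en-3-yn-1-yl]-5-oxooxolane-3-carboxylic acid
Conditions: LiOH, H2O2, THF/H2O 3:1, 0 °C; Na2SO3; HCl to pH 2
Reagents that add atoms: hydrogen peroxide, OO (as LiOOH; supplies the carboxyl OH oxygen)
Why: Hydroperoxide should cleave the exocyclic imide carbonyl selectively, any opened lactone re-closes on acidification, and the triisopropylsilyl alkyne is inert to hydroxide.

Step 6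
Reactants: 10 (R)-2-methylglycidol, [(2R)-2-methyloxiran-2-yl]methanol
Product: 11 (2R)-2-methyl-3-(phenylsulfonyl)propane-1,2-diol
Conditions: PhSO2Na (1.5 equiv), NH4Cl (1.5 equiv), MeOH/H2O 3:1, 65 °C
Reagents that add atoms: sodium benzenesulfinate, [Na+].[O-]S(=O)c1ccccc1
Why: SN2 opening of the epoxide at its unsubstituted carbon by the sulfur of the sulfinate leaves the quaternary stereocentre (the future C10) untouched.

Step 7
Reactants: 11 (2R)-2-methyl-3-(phenylsulfonyl)propane-1,2-diol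
Product: 12 (4R)-2,2,4-trimethyl-4-[(phenylsulfonyl)methyl]-1,3-dioxolane
Conditions: 2,2-dimethoxypropane, PPTS (cat.), CH2Cl2, rt
Reagents that add atoms: 2,2-dimethoxypropane, COC(C)(C)OC
Why: Acid-catalysed transacetalisation ties the 1,2-diol into a dioxolane that tolerates carbanion, hydride and enolate chemistry.

Step 8
Reactants: 9 lactone acid; 12 (4R)-2,2,4-trimethyl-4-[(phenylsulfonyl)methyl]-1,3-dioxolane
Product: 14 (4S,5R)-5-[(1Z)-2-methyl-4-(triisopropylsilyl)but-1-en-3-yn-1-yl]-4-{2-(phenylsulfonyl)-2-[(4R)-2,2,4-trimethyl-1,3-dioxolan-4-yl]acetyl}oxolan-2-one (epimers at the sulfonyl carbon), via acid chloride 13 (not isolated)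
Conditions: (COCl)2, DMF (cat.), CH2Cl2, 0 °C to rt, evaporate; 12 (2.2 equiv), n-BuLi (2.2 equiv), THF, −78 °C, then 13 in THF, −78 °C; AcOH quench at −78 °C
Reagents that add atoms: oxalyl chloride, O=C(Cl)C(Cl)=O (chlorine of 13 only)
Why: C-acylation of the α-sulfonyl carbanion by the acid chloride at −78 °C should outrun enolisation at C7, while the second equivalent of carbanion deprotonates the β-keto sulfone and so prevents over-addition.

Step 9
Reactants: 14 β-keto sulfone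
Product: 15 (4S,5R)-5-[(1Z)-2-methyl-4-(triisopropylsilyl)but-1-en-3-yn-1-yl]-4-{[(4S)-2,2,4-trimethyl-1,3-dioxolan-4-yl]acetyl}oxolan-2-one
Conditions: SmI2 (3 equiv), THF/MeOH 10:1, −78 °C
Reagents that add atoms: none
Why: Reductive desulfonylation of a β-keto sulfone by single-electron transfer gives the samarium enolate, which MeOH protonates, while lactone, ketone and enyne are not reduced at −78 °C.

Step 10
Reactants: 15 lactone ketone
Product: 16 (4R,5R)-4-{(1R)-1-hydroxy-2-[(4S)-2,2,4-trimethyl-1,3-dioxolan-4-yl]ethyl}-5-[(1Z)-2-methyl-4-(triisopropylsilyl)but-1-en-3-yn-1-yl]oxolan-2-one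
Conditions: LiBH(s-Bu)3 (1.2 equiv), THF, −78 °C; AcOH quench at −78 °C
Reagents that add atoms: none
Why: Felkin–Anh addition of the bulky hydride anti to the ring carbon C6, the largest α-substituent on C7, should set C8 as R.

Step 11
Reactants: 16 lactone alcohol
Product: 17 (1R)-1-[(2R,3R)-2-[(1Z)-2-methyl-4-(triisopropylsilyl)but-1-en-3-yn-1-yl]-5-oxooxolan-3-yl]-2-[(4S)-2,2,4-trimethyl-1,3-dioxolan-4-yl]ethyl 3-methylbutanoate
Conditions: isovaleric anhydride (2 equiv), DMAP (0.2 equiv), Et3N, CH2Cl2, rt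
Reagents that add atoms: 3-methylbutanoic anhydride, CC(C)CC(=O)OC(=O)CC(C)C
Why: DMAP-catalysed acylation of the only free hydroxyl, which also blocks translactonisation to O8.

Step 12
Reactants: 17 isovalerate
Product: 20 (1R)-1-[(2R,3R)-2-[(1Z)-2-methyl-4-(triisopropylsilyl)but-1-en-3-yn-1-yl]-4-methylidene-5-oxooxolan-3-yl]-2-[(4S)-2,2,4-trimethyl-1,3-dioxolan-4-yl]ethyl 3-methylbutanoate, via Mannich base 18 (not isolated), via trimethylammonium iodide 19 (not isolated)
Conditions: LiN(SiMe3)2 (1.1 equiv), THF, −78 °C; CH2=NMe2+ I− (3 equiv), −78 °C to rt; MeI (10 equiv), CH2Cl2, rt; aq NaHCO3, rt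
Reagents that add atoms: N,N-dimethylmethyleneiminium iodide, C=[N+](C)C.[I-] (CH2 of 20; NMe2 only in 18 and 19); iodomethane, CI (methyl of 19 only)
Why: The γ-lactone α-CH2 is several pKa units more acidic than the isovalerate α-CH2 and should be deprotonated selectively, after which Mannich reaction, N-methylation and E1cB loss of trimethylamine give the exocyclic methylene.

Step 13
Reactants: 20 silyl enyne methylene lactone
Product: 21 (1R)-1-[(2R,3R)-2-[(1Z)-4-iodo-2-methylbut-1-en-3-yn-1-yl]-4-methylidene-5-oxooxolan-3-yl]-2-[(4S)-2,2,4-trimethyl-1,3-dioxolan-4-yl]ethyl 3-methylbutanoate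
Conditions: AgF (1.5 equiv), N-iodosuccinimide (1.5 equiv), MeCN, rt, dark
Reagents that add atoms: N-iodosuccinimide, O=C1CCC(=O)N1I
Why: Fluoride-triggered desilylation to the silver acetylide and its iodination convert the silylalkyne directly into the iodoalkyne (desilylative halogenation).

Step 14
Reactants: 21 iodoalkyne acetonide
Product: 22 (1R,3S)-3,4-dihydroxy-1-[(2R,3R)-2-[(1Z)-4-iodo-2-methylbut-1-en-3-yn-1-yl]-4-methylidene-5-oxooxolan-3-yl]-3-methylbutyl 3-methylbutanoate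
Conditions: AcOH/H2O 4:1, 40 °C
Reagents that add atoms: none
Why: Acetal hydrolysis under conditions that leave ester, lactone and iodoalkyne intact.

Step 15
Reactants: 22 diol
Product: 23 (1R,3S)-3-hydroxy-1-[(2R,3R)-2-[(1Z)-4-iodo-2-methylbut-1-en-3-yn-1-yl]-4-methylidene-5-oxooxolan-3-yl]-3-methyl-4-oxobutyl 3-methylbutanoate
Conditions: SO3·pyridine (3 equiv), DMSO, i-Pr2NEt, CH2Cl2, 0 °C; used at once
Reagents that add atoms: none
Why: Parikh–Doering oxidation takes the primary alcohol to the aldehyde without glycol cleavage, and the tertiary hydroxyl cannot be oxidised.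

Step 16
Reactants: 23 iodoalkynyl α-hydroxy aldehyde
Product: 24 (6R,7R,8R,10S)-1,10-dihydroxy-8-(3-methylbutanoyloxy)germacra-4(Z),11(13)-dien-2-yn-12,6-olide (both C1 epimers)
Conditions: CrCl2 (8 equiv), NiCl2 (0.05 equiv), degassed THF, rt, 23 added over 8 h (final 0.003 M); aq NH4Cl
Reagents that add atoms: none
Why: Two equivalents of CrCl2, helped by zerovalent nickel formed from NiCl2 that inserts into the C–I bond and transmetalates, turn the iodoalkyne into an alkynyl species of trivalent chromium, which adds to the aldehyde carbon C1 (Nozaki–Hiyama–Kishi alkynylation). The closest known reaction type is the CrCl2/NiCl2 cyclisation of iodoalkynyl aldehydes to ten-membered enediyne carbocycles. The ten-membered carbocycle C1–C10 is closed by exo-trig attack on the aldehyde, with the C2≡C3 alkyne inside the ring. The new stereocentre C1 is not controlled and need not be, because both carbinol epimers give the same ynone in step 17. The step needs chemoselectivity for the aldehyde over lactone, ester and acrylate, and cyclisation over oligomerisation: the first should follow from the carbonyl selectivity of organochromium reagents and the non-enolisable α-quaternary aldehyde, the second from high dilution together with the Z alkene C4=C5 and the trans lactone, which turn the two chain ends toward each other.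

Step 17
Reactants: 24 macrocyclic propargylic diol
Product: 25 (6R,7R,8R,10S)-10-hydroxy-8-(3-methylbutanoyloxy)-1-oxogermacra-4(Z),11(13)-dien-2-yn-12,6-olide
Conditions: IBX (2 equiv), DMSO, rt
Reagents that add atoms: none
Why: IBX should oxidise the secondary propargylic alcohol of either C1 epimer to the ynone without cleaving the 1,2-diol, so the epimer mixture converges.

Step 18
Reactants: 25 α′-hydroxy ynone
Product: 26 target CNP0409052.1, (6R,7R,8R,10S)-8-(3-methylbutanoyloxy)-1-oxo-3,10-epoxygermacra-2,4(Z),11(13)-trien-12,6-olide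
Conditions: [(4-CF3C6H4)3P]AuCl (5 mol %), AgOTf (5 mol %), toluene, rt
Reagents that add atoms: none
Why: Cationic monovalent gold activates the ynone alkyne for anti 5-endo-dig attack of the C10 hydroxyl on C3 across the ten-membered ring, and protodeauration gives the 3(2H)-furanone (known cycloisomerisation of α′-hydroxy ynones).

Compound list
1 | (Z)-3-methylpent-2-en-4-yn-1-ol | OC/C=C(/C)C#C | starting material
2 | (Z)-3-methyl-5-(triisopropylsilyl)pent-2-en-4-yn-1-ol | OC/C=C(/C)C#C[Si](C(C)C)(C(C)C)C(C)C | intermediate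
3 | (Z)-3-methyl-5-(triisopropylsilyl)pent-2-en-4-ynal | O=C/C=C(/C)C#C[Si](C(C)C)(C(C)C)C(C)C | intermediate
4 | (S)-4-benzyloxazolidin-2-one | O=C1N[C@@H](Cc2ccccc2)CO1 | starting material
5 | methyl 4-chloro-4-oxobutanoate | COC(=O)CCC(Cl)=O | starting material
6 | methyl 4-[(4S)-4-benzyl-2-oxooxazolidin-3-yl]-4-oxobutanoate | COC(=O)CCC(=O)N1C(=O)OC[C@@H]1Cc1ccccc1 | intermediate
7 | methyl (3S,4R,5Z)-3-[(4S)-4-benzyl-2-oxooxazolidine-3-carbonyl]-4-hydroxy-6-methyl-8-(triisopropylsilyl)oct-5-en-7-ynoate (aldol adduct, not isolated) | COC(=O)C[C@H](C(=O)N1C(=O)OC[C@@H]1Cc1ccccc1)[C@H](O)/C=C(/C)C#C[Si](C(C)C)(C(C)C)C(C)C | intermediate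
8 | (4S)-4-benzyl-3-{(2R,3S)-2-[(1Z)-2-methyl-4-(triisopropylsilyl)but-1-en-3-yn-1-yl]-5-oxooxolane-3-carbonyl}oxazolidin-2-one | C1C(=O)O[C@H](/C=C(/C)C#C[Si](C(C)C)(C(C)C)C(C)C)[C@H]1C(=O)N1C(=O)OC[C@@H]1Cc1ccccc1 | intermediate
9 | (2R,3S)-2-[(1Z)-2-methyl-4-(triisopropylsilyl)but-1-en-3-yn-1-yl]-5-oxooxolane-3-carboxylic acid | C1C(=O)O[C@H](/C=C(/C)C#C[Si](C(C)C)(C(C)C)C(C)C)[C@H]1C(=O)O | intermediate
10 | (R)-2-methylglycidol, [(2R)-2-methyloxiran-2-yl]methanol | OC[C@]1(C)CO1 | starting material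
11 | (2R)-2-methyl-3-(phenylsulfonyl)propane-1,2-diol | OC[C@@](C)(O)CS(=O)(=O)c1ccccc1 | intermediate
12 | (4R)-2,2,4-trimethyl-4-[(phenylsulfonyl)methyl]-1,3-dioxolane | CC1(C)OC[C@](C)(CS(=O)(=O)c2ccccc2)O1 | intermediate
13 | (2R,3S)-2-[(1Z)-2-methyl-4-(triisopropylsilyl)but-1-en-3-yn-1-yl]-5-oxooxolane-3-carbonyl chloride (not isolated) | C1C(=O)O[C@H](/C=C(/C)C#C[Si](C(C)C)(C(C)C)C(C)C)[C@H]1C(Cl)=O | intermediate
14 | (4S,5R)-5-[(1Z)-2-methyl-4-(triisopropylsilyl)but-1-en-3-yn-1-yl]-4-{2-(phenylsulfonyl)-2-[(4R)-2,2,4-trimethyl-1,3-dioxolan-4-yl]acetyl}oxolan-2-one (epimers at the sulfonyl carbon) | C1C(=O)O[C@H](/C=C(/C)C#C[Si](C(C)C)(C(C)C)C(C)C)[C@H]1C(=O)C(S(=O)(=O)c1ccccc1)[C@@]1(C)COC(C)(C)O1 | intermediate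
15 | (4S,5R)-5-[(1Z)-2-methyl-4-(triisopropylsilyl)but-1-en-3-yn-1-yl]-4-{[(4S)-2,2,4-trimethyl-1,3-dioxolan-4-yl]acetyl}oxolan-2-one | C1C(=O)O[C@H](/C=C(/C)C#C[Si](C(C)C)(C(C)C)C(C)C)[C@H]1C(=O)C[C@@]1(C)COC(C)(C)O1 | intermediate
16 | (4R,5R)-4-{(1R)-1-hydroxy-2-[(4S)-2,2,4-trimethyl-1,3-dioxolan-4-yl]ethyl}-5-[(1Z)-2-methyl-4-(triisopropylsilyl)but-1-en-3-yn-1-yl]oxolan-2-one | C1C(=O)O[C@H](/C=C(/C)C#C[Si](C(C)C)(C(C)C)C(C)C)[C@H]1[C@H](O)C[C@@]1(C)COC(C)(C)O1 | intermediate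
17 | (1R)-1-[(2R,3R)-2-[(1Z)-2-methyl-4-(triisopropylsilyl)but-1-en-3-yn-1-yl]-5-oxooxolan-3-yl]-2-[(4S)-2,2,4-trimethyl-1,3-dioxolan-4-yl]ethyl 3-methylbutanoate | C1C(=O)O[C@H](/C=C(/C)C#C[Si](C(C)C)(C(C)C)C(C)C)[C@H]1[C@H](OC(=O)CC(C)C)C[C@@]1(C)COC(C)(C)O1 | intermediate
18 | α-(dimethylaminomethyl) lactone from 17 (Mannich base, C11 epimers, not isolated) | CN(C)CC1C(=O)O[C@H](/C=C(/C)C#C[Si](C(C)C)(C(C)C)C(C)C)[C@H]1[C@H](OC(=O)CC(C)C)C[C@@]1(C)COC(C)(C)O1 | intermediate
19 | trimethylammonium iodide of 18 (not isolated) | C[N+](C)(C)CC1C(=O)O[C@H](/C=C(/C)C#C[Si](C(C)C)(C(C)C)C(C)C)[C@H]1[C@H](OC(=O)CC(C)C)C[C@@]1(C)COC(C)(C)O1.[I-] | intermediate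
20 | (1R)-1-[(2R,3R)-2-[(1Z)-2-methyl-4-(triisopropylsilyl)but-1-en-3-yn-1-yl]-4-methylidene-5-oxooxolan-3-yl]-2-[(4S)-2,2,4-trimethyl-1,3-dioxolan-4-yl]ethyl 3-methylbutanoate | C=C1C(=O)O[C@H](/C=C(/C)C#C[Si](C(C)C)(C(C)C)C(C)C)[C@H]1[C@H](OC(=O)CC(C)C)C[C@@]1(C)COC(C)(C)O1 | intermediate
21 | (1R)-1-[(2R,3R)-2-[(1Z)-4-iodo-2-methylbut-1-en-3-yn-1-yl]-4-methylidene-5-oxooxolan-3-yl]-2-[(4S)-2,2,4-trimethyl-1,3-dioxolan-4-yl]ethyl 3-methylbutanoate | C=C1C(=O)O[C@H](/C=C(/C)C#CI)[C@H]1[C@H](OC(=O)CC(C)C)C[C@@]1(C)COC(C)(C)O1 | intermediate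
22 | (1R,3S)-3,4-dihydroxy-1-[(2R,3R)-2-[(1Z)-4-iodo-2-methylbut-1-en-3-yn-1-yl]-4-methylidene-5-oxooxolan-3-yl]-3-methylbutyl 3-methylbutanoate | C=C1C(=O)O[C@H](/C=C(/C)C#CI)[C@H]1[C@H](OC(=O)CC(C)C)C[C@](C)(O)CO | intermediate
23 | (1R,3S)-3-hydroxy-1-[(2R,3R)-2-[(1Z)-4-iodo-2-methylbut-1-en-3-yn-1-yl]-4-methylidene-5-oxooxolan-3-yl]-3-methyl-4-oxobutyl 3-methylbutanoate | C=C1C(=O)O[C@H](/C=C(/C)C#CI)[C@H]1[C@H](OC(=O)CC(C)C)C[C@](C)(O)C=O | intermediate
24 | (6R,7R,8R,10S)-1,10-dihydroxy-8-(3-methylbutanoyloxy)germacra-4(Z),11(13)-dien-2-yn-12,6-olide (C1 epimers) | C=C1C(=O)O[C@@H]2/C=C(/C)C#CC(O)[C@](C)(C[C@@H](OC(=O)CC(C)C)[C@@H]12)O | intermediate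
25 | (6R,7R,8R,10S)-10-hydroxy-8-(3-methylbutanoyloxy)-1-oxogermacra-4(Z),11(13)-dien-2-yn-12,6-olide | C=C1C(=O)O[C@@H]2/C=C(/C)C#CC(=O)[C@](C)(C[C@@H](OC(=O)CC(C)C)[C@@H]12)O | intermediate
26 | CNP0409052.1, (6R,7R,8R,10S)-8-(3-methylbutanoyloxy)-1-oxo-3,10-epoxygermacra-2,4(Z),11(13)-trien-12,6-olide | C=C1C(=O)O[C@@H]2/C=C(/C)C3=CC(=O)[C@](C)(C[C@@H](OC(=O)CC(C)C)[C@@H]12)O3 | target

Total step count: 18. Longest linear sequence: 15 steps (steps 1, 2, 4, 5, 8–18).

Steps most likely to fail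

Step 16. Intermolecular coupling may outrun ring closure, the C–I bond may be reduced to C–H before the carbon–carbon bond forms, or the Lewis-acidic chromium salts may trigger an α-ketol shift of the hydroxy aldehyde. The fallback replaces reductive metalation of a C–I bond by amine/Zn(OTf)2-mediated addition of the free alkyne C–H to the same non-enolisable aldehyde. It sets out from 20: Bu4NF buffered with AcOH in THF should give the terminal alkyne (1R)-1-[(2R,3R)-2-[(1Z)-2-methylbut-1-en-3-yn-1-yl]-4-methylidene-5-oxooxolan-3-yl]-2-[(4S)-2,2,4-trimethyl-1,3-dioxolan-4-yl]ethyl 3-methylbutanoate F1. Aqueous AcOH should then give the diol (1R,3S)-3,4-dihydroxy-3-methyl-1-[(2R,3R)-2-[(1Z)-2-methylbut-1-en-3-yn-1-yl]-4-methylidene-5-oxooxolan-3-yl]butyl 3-methylbutanoate F2, and SO3·pyridine/DMSO the hydroxy aldehyde (1R,3S)-3-hydroxy-3-methyl-1-[(2R,3R)-2-[(1Z)-2-methylbut-1-en-3-yn-1-yl]-4-methylidene-5-oxooxolan-3-yl]-4-oxobutyl 3-methylbutanoate F3. Slow addition of F3 to Zn(OTf)2 and Et3N in toluene at 40 °C should close the C1–C2 bond through the zinc acetylide, and the fallback comes back to the route at 24.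

Step 8. The carbanion may enolise the acid chloride toward a ketene (loss of the C7 configuration), or β-elimination may open the lactone. The fallback forms the C8–C9 bond before the lactone exists and sets C6 and C7 afterwards by a ketone aldol. It sets out from 12, 5 and 3: lithiated 12 and 5 (THF, −78 °C) should give methyl 4-oxo-5-(phenylsulfonyl)-5-[(4R)-2,2,4-trimethyl-1,3-dioxolan-4-yl]pentanoate F4. SmI2 in THF/MeOH should then give methyl 4-oxo-5-[(4S)-2,2,4-trimethyl-1,3-dioxolan-4-yl]pentanoate F5. Enolisation at the less hindered CH2 with a diisopinocampheylboron triflate (Ipc2BOTf, i-Pr2NEt; the antipode chosen for the 3S,4R syn adduct) and addition to 3 should give methyl (3S,4R,5Z)-4-hydroxy-6-methyl-3-{[(4S)-2,2,4-trimethyl-1,3-dioxolan-4-yl]acetyl}-8-(triisopropylsilyl)oct-5-en-7-ynoate F6. If reagent control is poor, n-Bu2BOTf and separation of the two syn diastereomers would serve instead. PPTS-catalysed lactonisation of F6 comes back to the route at 15.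

Step 10. Hydride delivery may show poor facial selectivity, or chelation may reverse it. The fallback replaces facial control by SN2 inversion and sets out from 15: whichever reduction gives mainly the epimer (Zn(BH4)2 under chelation control if needed) should supply (4R,5R)-4-{(1S)-1-hydroxy-2-[(4S)-2,2,4-trimethyl-1,3-dioxolan-4-yl]ethyl}-5-[(1Z)-2-methyl-4-(triisopropylsilyl)but-1-en-3-yn-1-yl]oxolan-2-one F7. Mitsunobu esterification of F7 with 3-methylbutanoic acid (PPh3, diisopropyl azodicarboxylate, toluene, 0 °C to rt) inverts C8 and installs the ester in one operation, coming back to the route at 17.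

Further compounds
F1 | step 16 | (1R)-1-[(2R,3R)-2-[(1Z)-2-methylbut-1-en-3-yn-1-yl]-4-methylidene-5-oxooxolan-3-yl]-2-[(4S)-2,2,4-trimethyl-1,3-dioxolan-4-yl]ethyl 3-methylbutanoate | C=C1C(=O)O[C@H](/C=C(/C)C#C)[C@H]1[C@H](OC(=O)CC(C)C)C[C@@]1(C)COC(C)(C)O1
F2 | step 16 | (1R,3S)-3,4-dihydroxy-3-methyl-1-[(2R,3R)-2-[(1Z)-2-methylbut-1-en-3-yn-1-yl]-4-methylidene-5-oxooxolan-3-yl]butyl 3-methylbutanoate | C=C1C(=O)O[C@H](/C=C(/C)C#C)[C@H]1[C@H](OC(=O)CC(C)C)C[C@](C)(O)CO
F3 | step 16 | (1R,3S)-3-hydroxy-3-methyl-1-[(2R,3R)-2-[(1Z)-2-methylbut-1-en-3-yn-1-yl]-4-methylidene-5-oxooxolan-3-yl]-4-oxobutyl 3-methylbutanoate | C=C1C(=O)O[C@H](/C=C(/C)C#C)[C@H]1[C@H](OC(=O)CC(C)C)C[C@](C)(O)C=O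
F4 | step 8 | methyl 4-oxo-5-(phenylsulfonyl)-5-[(4R)-2,2,4-trimethyl-1,3-dioxolan-4-yl]pentanoate (C5 epimers) | COC(=O)CCC(=O)C(S(=O)(=O)c1ccccc1)[C@@]1(C)COC(C)(C)O1
F5 | step 8 | methyl 4-oxo-5-[(4S)-2,2,4-trimethyl-1,3-dioxolan-4-yl]pentanoate | COC(=O)CCC(=O)C[C@@]1(C)COC(C)(C)O1
F6 | step 8 | methyl (3S,4R,5Z)-4-hydroxy-6-methyl-3-{[(4S)-2,2,4-trimethyl-1,3-dioxolan-4-yl]acetyl}-8-(triisopropylsilyl)oct-5-en-7-ynoate | COC(=O)C[C@H](C(=O)C[C@@]1(C)COC(C)(C)O1)[C@H](O)/C=C(/C)C#C[Si](C(C)C)(C(C)C)C(C)C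
F7 | step 10 | (4R,5R)-4-{(1S)-1-hydroxy-2-[(4S)-2,2,4-trimethyl-1,3-dioxolan-4-yl]ethyl}-5-[(1Z)-2-methyl-4-(triisopropylsilyl)but-1-en-3-yn-1-yl]oxolan-2-one | C1C(=O)O[C@H](/C=C(/C)C#C[Si](C(C)C)(C(C)C)C(C)C)[C@H]1[C@@H](O)C[C@@]1(C)COC(C)(C)O1
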